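**Assumption:** an (R)-selective ketoreductase for ketone 9 is taken as a hit from a commercial KRED screening panel; compounds 1, 2 and 6 are bought.

## Retrosynthetic overview

1. Target ⇒ 6,8-dimethoxy lactone: the 8-OH is freed last by chelation-directed cleavage of the peri methyl ether; the side-chain ketone travels as a dioxolane.
2. Lactone C1–O2 ⇒ (R)-hydroxy ester, whose carbinol stereocentre comes from a ketoreductase reduction of a benzyl alkyl ketone.
3. C3–C4 ⇒ laterally lithiated ethyl 2,4-dimethoxy-6-methylbenzoate plus the Weinreb amide of ketal-protected 7-oxododecanoic acid.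
4. Side chain ⇒ ethyl 7-chloro-7-oxoheptanoate plus pentylmagnesium bromide (C7–C8 bond).
5. Ring order: the arene is bought intact; the temporary dioxolane is formed first; the lactone is the only skeletal ring formed, after the stereocentre is set.

## Route

**Step 1**
Reactants: 1 ethyl 7-chloro-7-oxoheptanoate; 2 pentylmagnesium bromide
Product: 3 ethyl 7-oxododecanoate
Conditions: Fe(acac)3 (3 mol %), THF, –78 °C, 2 (1.1 equiv) added dropwise; aq. NH4Cl
Reagents that add atoms: none
Why: Iron-catalysed Grignard acylation of an acid chloride (Kumada-type cross-coupling) is far faster at –78 °C than addition to the ester or to the product ketone, so the mono-ketone forms cleanly.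

**Step 2**
Reactants: 3 ethyl 7-oxododecanoate
Product: 4 ethyl 6-(2-pentyl-1,3-dioxolan-2-yl)hexanoate
Conditions: ethylene glycol (3 equiv), p-TsOH·H2O (5 mol %), toluene, reflux, Dean–Stark
Reagents that add atoms: ethylene glycol, OCCO
Why: Acid-catalysed ketalisation with azeotropic water removal masks the chain ketone against the later carbanion and reductase steps (any glycol ester formed converges in step 3).

**Step 3**
Reactants: 4 ethyl 6-(2-pentyl-1,3-dioxolan-2-yl)hexanoate
Product: 5 N-methoxy-N-methyl-6-(2-pentyl-1,3-dioxolan-2-yl)hexanamide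
Conditions: MeNH(OMe)·HCl (1.5 equiv), i-PrMgCl (3.0 equiv), THF, –20 → 0 °C; aq. NH4Cl
Reagents that add atoms: N,O-dimethylhydroxylamine hydrochloride, CNOC.Cl
Why: Direct ester aminolysis by the chloromagnesium amide of N,O-dimethylhydroxylamine (Weinreb amide synthesis) is a high-yielding reaction that leaves the base-stable ketal untouched.

**Step 4**
Reactants: 6 ethyl 2,4-dimethoxy-6-methylbenzoate; 5 N-methoxy-N-methyl-6-(2-pentyl-1,3-dioxolan-2-yl)hexanamide
Product: 9 ethyl 2,4-dimethoxy-6-[2-oxo-7-(2-pentyl-1,3-dioxolan-2-yl)heptyl]benzoate, via benzylic lithium species 7 (not isolated), via tetrahedral lithium chelate 8 (not isolated)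
Conditions: 6 (1.5 equiv), LDA (1.6 equiv, commercial solution), THF, –78 °C, 30 min; then 5 (1.0 equiv), –78 °C, 1 h; sat. aq. NH4Cl at –78 °C
Reagents that add atoms: none
Why: Lateral (benzylic) lithiation of the hindered ortho-toluate followed by Weinreb ketone synthesis gives the ketone only on quench, because the N,O-chelated adduct blocks over-addition and the 2,6-disubstituted ester resists self-condensation.

**Step 5**
Reactants: 9 ethyl 2,4-dimethoxy-6-[2-oxo-7-(2-pentyl-1,3-dioxolan-2-yl)heptyl]benzoate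
Product: 10 ethyl 2-[(2R)-2-hydroxy-7-(2-pentyl-1,3-dioxolan-2-yl)heptyl]-4,6-dimethoxybenzoate
Conditions: (R)-selective ketoreductase (KRED, an NADPH-dependent alcohol dehydrogenase), NADP+ (cat.), i-PrOH (20 % v/v, hydride donor), KPi buffer (0.1 M, pH 7.0, 1 mM MgSO4), 30 °C, 24–48 h; EtOAc extraction
Reagents that add atoms: none
Why: Enzymatic asymmetric carbonyl reduction: the ketoreductase delivers the NADPH hydride to the Si face of the only free ketone and sets the carbinol (future C3) as R, at neutral pH where ester and ketal are inert.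

**Step 6**
Reactants: 10 ethyl 2-[(2R)-2-hydroxy-7-(2-pentyl-1,3-dioxolan-2-yl)heptyl]-4,6-dimethoxybenzoate
Product: 12 (3R)-6,8-dimethoxy-3-[5-(2-pentyl-1,3-dioxolan-2-yl)pentyl]isochroman-1-one, via sodium alkoxide 11 (not isolated)
Conditions: NaH (1.1 equiv), THF, 0 °C → rt; sat. aq. NH4Cl
Reagents that add atoms: none
Why: Intramolecular transesterification (lactonisation) of the alkoxide onto the ortho ester closes the six-membered lactone without touching the C–O bond of the stereocentre, so the R configuration is retained.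

**Step 7**
Reactants: 12 (3R)-6,8-dimethoxy-3-[5-(2-pentyl-1,3-dioxolan-2-yl)pentyl]isochroman-1-one
Product: 13 (3R)-6,8-dimethoxy-3-(6-oxoundecyl)isochroman-1-one
Conditions: 2 M aq. HCl, THF, rt
Reagents that add atoms: water, O
Why: Acid-catalysed ketal hydrolysis liberates the chain ketone under conditions in which the lactone and the non-epimerisable C3 centre are stable.

**Step 8**
Reactants: 13 (3R)-6,8-dimethoxy-3-(6-oxoundecyl)isochroman-1-one
Product: 15 (3R)-8-hydroxy-6-methoxy-3-(6-oxoundecyl)isochroman-1-one, via aryloxydichloroborane 14 (not isolated)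
Conditions: BCl3 (1 M in CH2Cl2, 3 equiv), CH2Cl2, –78 → 0 °C; then H2O
Reagents that add atoms: none
Why: Chelation-directed Lewis-acid ether cleavage: BCl3 bound to the lactone carbonyl removes only the peri 8-O-methyl group through a six-membered chelate, leaving the 6-OMe, the ketone and C3 untouched.

## Compound list

1 | ethyl 7-chloro-7-oxoheptanoate | CCOC(=O)CCCCCC(=O)Cl | starting material
2 | pentylmagnesium bromide | CCCCC[Mg]Br | starting material
3 | ethyl 7-oxododecanoate | CCOC(=O)CCCCCC(=O)CCCCC | intermediate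
4 | ethyl 6-(2-pentyl-1,3-dioxolan-2-yl)hexanoate | CCOC(=O)CCCCCC1(CCCCC)OCCO1 | intermediate
5 | N-methoxy-N-methyl-6-(2-pentyl-1,3-dioxolan-2-yl)hexanamide | CON(C)C(=O)CCCCCC1(CCCCC)OCCO1 | intermediate
6 | ethyl 2,4-dimethoxy-6-methylbenzoate | CCOC(=O)c1c(C)cc(OC)cc1OC | starting material
7 | ethyl 2-(lithiomethyl)-4,6-dimethoxybenzoate (benzylic lithium species) | CCOC(=O)c1c(C[Li])cc(OC)cc1OC | intermediate
8 | lithium N,O-chelated tetrahedral adduct of 7 and 5 | CCOC(=O)c1c(CC(O[Li])(CCCCCC2(CCCCC)OCCO2)N(C)OC)cc(OC)cc1OC | intermediate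
9 | ethyl 2,4-dimethoxy-6-[2-oxo-7-(2-pentyl-1,3-dioxolan-2-yl)heptyl]benzoate | CCOC(=O)c1c(CC(=O)CCCCCC2(CCCCC)OCCO2)cc(OC)cc1OC | intermediate
10 | ethyl 2-[(2R)-2-hydroxy-7-(2-pentyl-1,3-dioxolan-2-yl)heptyl]-4,6-dimethoxybenzoate | CCOC(=O)c1c(C[C@H](O)CCCCCC2(CCCCC)OCCO2)cc(OC)cc1OC | intermediate
11 | sodium alkoxide of 10 | CCOC(=O)c1c(C[C@H]([O-])CCCCCC2(CCCCC)OCCO2)cc(OC)cc1OC.[Na+] | intermediate
12 | (3R)-6,8-dimethoxy-3-[5-(2-pentyl-1,3-dioxolan-2-yl)pentyl]isochroman-1-one | CCCCCC1(CCCCC[C@@H]2Cc3cc(OC)cc(OC)c3C(=O)O2)OCCO1 | intermediate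
13 | (3R)-6,8-dimethoxy-3-(6-oxoundecyl)isochroman-1-one | CCCCCC(=O)CCCCC[C@@H]1Cc2cc(OC)cc(OC)c2C(=O)O1 | intermediate
14 | (3R)-8-(dichloroboryloxy)-6-methoxy-3-(6-oxoundecyl)isochroman-1-one | CCCCCC(=O)CCCCC[C@@H]1Cc2cc(OC)cc(OB(Cl)Cl)c2C(=O)O1 | intermediate
15 | (3R)-8-hydroxy-6-methoxy-3-(6-oxoundecyl)isochroman-1-one | CCCCCC(=O)CCCCC[C@@H]1Cc2cc(OC)cc(O)c2C(=O)O1 | target

## Summary

Total step count: 8. Longest linear sequence: 8 steps (1 → 3 → 4 → 5 → 9 → 10 → 12 → 13 → 15); compound 6 enters at step 4.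

**Three steps most likely to fail**

**Step 4 (lateral lithiation and acylation).** The risks are enolisation of the Weinreb amide by the benzylic anion and cyclisation of the adduct onto the ester to give an isocoumarin. The fallback sets out from 5 (with 6) and comes back at 9. Amide 5 is reduced with DIBAL-H (THF, –78 °C) to 6-(2-pentyl-1,3-dioxolan-2-yl)hexanal F1. The lithiated toluate 7 (from 6 and LDA) is added to this aldehyde at –78 °C, and the alkoxide lactonises on warming to racemic 6,8-dimethoxy-3-[5-(2-pentyl-1,3-dioxolan-2-yl)pentyl]isochroman-1-one F2. The lactone is opened with KOH in aqueous ethanol and the carboxylate is O-alkylated with EtI in DMF to give racemic ethyl 2-[2-hydroxy-7-(2-pentyl-1,3-dioxolan-2-yl)heptyl]-4,6-dimethoxybenzoate F3. Dess–Martin oxidation (NaHCO3, CH2Cl2) then gives ketone 9, which rejoins the route at step 5.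

**Step 5 (ketoreductase on a benzyl alkyl ketone with two large substituents).** The risk is that no panel enzyme combines useful rate with high R selectivity for this lipophilic ketone. Partial spontaneous lactonisation of 10 is harmless, because it converges in step 6. The fallback sets out from 5 and comes back at 12; it moves the enzymatic reduction to a small/large α-chloroketone, a privileged reductase substrate.
- Chloromethyllithium (ICH2Cl, MeLi·LiBr, THF, –78 °C) converts 5 into 1-chloro-7-(2-pentyl-1,3-dioxolan-2-yl)heptan-2-one F4.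
- A ketoreductase (NADP+, i-PrOH, pH 7 buffer) reduces it to (2R)-1-chloro-7-(2-pentyl-1,3-dioxolan-2-yl)heptan-2-ol F5.
- K2CO3 in MeOH closes this to (2R)-2-[5-(2-pentyl-1,3-dioxolan-2-yl)pentyl]oxirane F6.
- Bought 3,5-dimethoxyphenylmagnesium bromide with CuI (10 mol %, THF, –30 → 0 °C) opens the epoxide at the terminal carbon to give (2R)-1-(3,5-dimethoxyphenyl)-7-(2-pentyl-1,3-dioxolan-2-yl)heptan-2-ol F7.
- NBS (MeCN, 0 °C) brominates ortho to the side chain and para to a methoxy group, giving (2R)-1-(2-bromo-3,5-dimethoxyphenyl)-7-(2-pentyl-1,3-dioxolan-2-yl)heptan-2-ol F8.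
- Pd-catalysed carbonylative lactonisation (Pd(OAc)2, Xantphos, CO 1 atm, Et3N, toluene, 90 °C) delivers 12, which rejoins the route at step 7.

**Step 8 (selective 8-O-demethylation).** The risks are incomplete reaction, or loss of the 6-OMe as well. The fallback sets out from 13 and comes back at 15. Excess BBr3 (CH2Cl2, –78 °C → rt) removes both methyl groups to give (3R)-6,8-dihydroxy-3-(6-oxoundecyl)isochroman-1-one F9. MeI (1.05 equiv) with K2CO3 in acetone at rt then methylates only the free, more acidic 6-OH, because the 8-OH is hydrogen-bonded to the lactone carbonyl; this gives 15.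

## Further compounds

F1 | step 4 | 6-(2-pentyl-1,3-dioxolan-2-yl)hexanal | O=CCCCCCC1(CCCCC)OCCO1
F2 | step 4 | racemic 6,8-dimethoxy-3-[5-(2-pentyl-1,3-dioxolan-2-yl)pentyl]isochroman-1-one | CCCCCC1(CCCCCC2Cc3cc(OC)cc(OC)c3C(=O)O2)OCCO1
F3 | step 4 | racemic ethyl 2-[2-hydroxy-7-(2-pentyl-1,3-dioxolan-2-yl)heptyl]-4,6-dimethoxybenzoate | CCOC(=O)c1c(CC(O)CCCCCC2(CCCCC)OCCO2)cc(OC)cc1OC
F4 | step 5 | 1-chloro-7-(2-pentyl-1,3-dioxolan-2-yl)heptan-2-one | ClCC(=O)CCCCCC1(CCCCC)OCCO1
F5 | step 5 | (2R)-1-chloro-7-(2-pentyl-1,3-dioxolan-2-yl)heptan-2-ol | ClC[C@H](O)CCCCCC1(CCCCC)OCCO1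
F6 | step 5 | (2R)-2-[5-(2-pentyl-1,3-dioxolan-2-yl)pentyl]oxirane | CCCCCC1(CCCCC[C@@H]2CO2)OCCO1
F7 | step 5 | (2R)-1-(3,5-dimethoxyphenyl)-7-(2-pentyl-1,3-dioxolan-2-yl)heptan-2-ol | COc1cc(C[C@H](O)CCCCCC2(CCCCC)OCCO2)cc(OC)c1
F8 | step 5 | (2R)-1-(2-bromo-3,5-dimethoxyphenyl)-7-(2-pentyl-1,3-dioxolan-2-yl)heptan-2-ol | COc1cc(OC)c(Br)c(C[C@H](O)CCCCCC2(CCCCC)OCCO2)c1
F9 | step 8 | (3R)-6,8-dihydroxy-3-(6-oxoundecyl)isochroman-1-one | CCCCCC(=O)CCCCC[C@@H]1Cc2cc(O)cc(O)c2C(=O)O1
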